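The meso target is cut at O1–C2 and at the bond between C3 and its hydroxymethyl carbon; both fall on an aryl alkyne C2≡C3 held by the C5 carbinol, in which the anti C4/C5 pair is already in place. In one palladium-catalysed oxidative operation the C5 hydroxyl closes the five-membered oxygen ring onto the aryl-bearing alkyne carbon (O1–C2) and the C3–palladium bond is trapped by CO and methanol as the ester that later becomes the C3 CH2OH. The precursor is the racemic anti 1,4-diaryl homopropargylic alcohol with benzyl-capped phenols and a silylated C4 hydroxymethyl group; directed hydrogenation and C3 epimerisation through a cis-lactone then complete the ring stereochemistry.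

Key step: step 6

Remark on symmetry: the target (2S,3R,4S,5R, identical aryl groups) has a mirror plane through O1 and the midpoint of C3–C4, so every chiral intermediate is made as a racemate and descriptors give relative configuration; ring numbering throughout is O1, C2 and C5 (aryl), C3 and C4 (one-carbon arms).

Remark on the precursor: the primary hydroxyl is carried as a tert-butyldiphenylsilyl ether, because the traces of HI and I2 that the carbonylation generates in warm methanol could strip a tert-butyldimethylsilyl ether and free a second homopropargylic hydroxyl able to close a competing ring; (tert-butyldiphenylsilyloxy)acetaldehyde is taken as a catalogue aldehyde.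

Step 1
Reactants: 1 syringaldehyde; 2 benzyl bromide
Product: 3 4-(benzyloxy)-3,5-dimethoxybenzaldehyde
Conditions: K2CO3, DMF, 60 °C
Reagents that add atoms: benzyl bromide (2), BrCc1ccccc1
Why: Williamson etherification of an acidic phenoxide with a primary benzylic bromide, with no competing nucleophile in the molecule.

Step 2
Reactants: 3 4-(benzyloxy)-3,5-dimethoxybenzaldehyde; 4 dimethyl (1-diazo-2-oxopropyl)phosphonate
Product: 5 2-(benzyloxy)-5-ethynyl-1,3-dimethoxybenzene
Conditions: K2CO3, MeOH–THF, 0 °C to rt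
Reagents that add atoms: dimethyl (1-diazo-2-oxopropyl)phosphonate (4), COP(=O)(OC)C(=[N+]=[N-])C(C)=O
Why: Seyferth–Gilbert homologation in the Ohira–Bestmann variant turns a non-enolisable aryl aldehyde into the terminal alkyne under carbonate/methanol conditions that leave the aryl ethers untouched.

Step 3
Reactants: 5 2-(benzyloxy)-5-ethynyl-1,3-dimethoxybenzene; 6 (tert-butyldiphenylsilyloxy)acetaldehyde
Product: 8 rac-4-[4-(benzyloxy)-3,5-dimethoxyphenyl]-1-(tert-butyldiphenylsilyloxy)but-3-yn-2-ol, via lithium acetylide 7 (not isolated)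
Conditions: n-BuLi, THF, −78 °C; then 6, −78 to 0 °C; H2O
Reagents that add atoms: none
Why: carbonyl alkynylation, in which the lithium acetylide adds 1,2 to the α-silyloxy aldehyde at −78 °C faster than it enolises it; the carbinol centre forms as a racemate, which suffices.

Step 4
Reactants: 8 rac-4-[4-(benzyloxy)-3,5-dimethoxyphenyl]-1-(tert-butyldiphenylsilyloxy)but-3-yn-2-ol
Product: 9 rac-4-[4-(benzyloxy)-3,5-dimethoxyphenyl]-1-(tert-butyldiphenylsilyloxy)but-3-yn-2-yl methanesulfonate
Conditions: MsCl, Et3N, CH2Cl2, −78 to −20 °C; used crude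
Reagents that add atoms: methanesulfonyl chloride, CS(Cl)(=O)=O
Why: sulfonylation of a secondary propargylic alcohol through the sulfene at low temperature; the aryl-conjugated mesylate should be carried on without chromatography because it ionises easily.

Step 5
Reactants: 9 rac-4-[4-(benzyloxy)-3,5-dimethoxyphenyl]-1-(tert-butyldiphenylsilyloxy)but-3-yn-2-yl methanesulfonate; 3 4-(benzyloxy)-3,5-dimethoxybenzaldehyde
Product: 11 rac-(1R,2S)-1,4-bis[4-(benzyloxy)-3,5-dimethoxyphenyl]-2-[(tert-butyldiphenylsilyloxy)methyl]but-3-yn-1-ol (anti), via allenylindium iodide mesylate 10 (not isolated)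
Conditions: PdCl2(dppf) (5 mol%), InI (1.4 equiv), THF–HMPA 3:1, rt
Reagents that add atoms: none
Why: Marshall propargylation, in which zerovalent palladium (formed in situ) displaces the mesylate anti SN2′, InI transmetallates to allenylindium 10, and 10 adds to aldehyde 3 at its γ-carbon through a cyclic SE2′ transition state in which the aldehyde aryl group and the CH2OSi arm avoid each other, which sets the anti C4/C5 pair.

Step 6
Reactants: 11 rac-(1R,2S)-1,4-bis[4-(benzyloxy)-3,5-dimethoxyphenyl]-2-[(tert-butyldiphenylsilyloxy)methyl]but-3-yn-1-ol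
Product: 12 methyl rac-(4S,5R)-2,5-bis[4-(benzyloxy)-3,5-dimethoxyphenyl]-4-[(tert-butyldiphenylsilyloxy)methyl]-4,5-dihydrofuran-3-carboxylate (4,5-trans)
Conditions: PdI2 (5 mol%), KI (50 mol%), CO–air 4:1 (40 atm), MeOH–MeCN 1:1, 70 °C
Reagents that add atoms: carbon monoxide, [C-]#[O+]; methanol, CO
Why: PdI2 with excess KI gives [PdI4]2−, a divalent palladium species that binds the alkyne; the C5 hydroxyl then attacks the aryl-bearing alkyne carbon anti to the metal, CO inserts into the resulting C3 vinyl–palladium bond, and methanolysis of the acyl–palladium bond releases ester 12, HI and zerovalent palladium, which O2 and HI return to PdI2. The closest known reaction type is the PdI2/KI oxidative heterocyclisation–alkoxycarbonylation of alkynols (3-yne-1,2-diols to furan-3-carboxylates) and of 2-alkynylphenols. The one ring closes in the 5-endo-dig mode (O1–C2); the 4-exo-dig alternative is strained and would aim at the less electrophilic alkyne carbon. No stereocentre is created, and the anti C4/C5 pair of 11 is carried through unchanged as the 4,5-trans relation of 12. The step needs the secondary hydroxyl and not the primary oxygen as ring oxygen, and oxypalladation rather than carbonylation of the hydroxyl or protonolysis of the vinyl–palladium bond: the acid-stable silyl ether keeps the primary oxygen masked against traces of HI and I2, the electron-rich aryl group polarises the internal alkyne towards attack at C2 while its two substituents disfavour insertion into an alkoxycarbonyl–palladium bond, and the CO pressure makes insertion faster than protonolysis.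

Step 7
Reactants: 12 methyl rac-(4S,5R)-2,5-bis[4-(benzyloxy)-3,5-dimethoxyphenyl]-4-[(tert-butyldiphenylsilyloxy)methyl]-4,5-dihydrofuran-3-carboxylate
Product: 13 methyl rac-(4S,5R)-2,5-bis[4-(benzyloxy)-3,5-dimethoxyphenyl]-4-(hydroxymethyl)-4,5-dihydrofuran-3-carboxylate
Conditions: Bu4NF, AcOH, THF, 0 °C to rt
Reagents that add atoms: none
Why: fluoride-mediated desilylation driven by the Si–F bond, with acetic acid buffering so that the freed alkoxide does not attack the neighbouring unsaturated ester; benzyl ethers and the vinylogous carbonate are inert.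

Step 8
Reactants: 13 methyl rac-(4S,5R)-2,5-bis[4-(benzyloxy)-3,5-dimethoxyphenyl]-4-(hydroxymethyl)-4,5-dihydrofuran-3-carboxylate
Product: 14 methyl rac-(2S,3R,4S,5R)-2,5-bis[4-(benzyloxy)-3,5-dimethoxyphenyl]-4-(hydroxymethyl)tetrahydrofuran-3-carboxylate (2,3-cis, 3,4-trans, 4,5-trans, 2,5-cis)
Conditions: H2 (5 atm), [Ir(cod)(PCy3)(py)]PF6 (10 mol%), CH2Cl2, rt
Reagents that add atoms: none
Why: hydroxyl-directed homogeneous hydrogenation, in which the C4 CH2OH binds the cationic iridium centre so that both hydrogens reach the tetrasubstituted C2=C3 bond from the face of that group; this substrate control places the C2 aryl cis to the C5 aryl and the C3 ester trans to the CH2OH, and the benzyl ethers are not cleaved by this catalyst.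

Step 9
Reactants: 14 methyl rac-(2S,3R,4S,5R)-2,5-bis[4-(benzyloxy)-3,5-dimethoxyphenyl]-4-(hydroxymethyl)tetrahydrofuran-3-carboxylate
Product: 16 rac-(3aS,4R,6S,6aS)-4,6-bis[4-(benzyloxy)-3,5-dimethoxyphenyl]tetrahydro-1H,3H-furo[3,4-c]furan-1-one (cis-fused, both aryl groups exo), via C3-epimeric hydroxy ester 15 (not isolated)
Conditions: NaOMe (0.3 equiv), THF–MeOH 10:1, 40 °C; then AcOH
Reagents that add atoms: none
Why: base-mediated ester epimerisation coupled to lactonisation, in which methoxide equilibrates C3 through the ester enolate and only epimer 15 (ester cis to the C4 CH2OH) can close the cis-fused γ-lactone, which drains the equilibrium and fixes the 3,4-cis and 2,3-trans relations; C2 should hold because expulsion of O1 from the ring enolate is a geometrically disfavoured reverse 5-endo-trig process.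

Step 10
Reactants: 16 rac-(3aS,4R,6S,6aS)-4,6-bis[4-(benzyloxy)-3,5-dimethoxyphenyl]tetrahydro-1H,3H-furo[3,4-c]furan-1-one
Product: 17 meso-(2S,3R,4S,5R)-{2,5-bis[4-(benzyloxy)-3,5-dimethoxyphenyl]tetrahydrofuran-3,4-diyl}dimethanol
Conditions: LiAlH4, THF, 0 °C to rt; H2O, aq NaOH
Reagents that add atoms: none
Why: hydride reduction of a lactone to the 1,4-diol, which touches no stereocentre and leaves the benzyl ethers and the ring ether alone.

Step 11
Reactants: 17 meso-(2S,3R,4S,5R)-{2,5-bis[4-(benzyloxy)-3,5-dimethoxyphenyl]tetrahydrofuran-3,4-diyl}dimethanol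
Product: 18 (2S,3R,4S,5R)-[2,5-bis(4-hydroxy-3,5-dimethoxyphenyl)tetrahydrofuran-3,4-diyl]dimethanol (meso; CNP0170897.5)
Conditions: H2 (1 atm), 10% Pd/C, EtOAc–MeOH, rt
Reagents that add atoms: none
Why: catalytic hydrogenolysis of the two aryl benzyl ethers, which at 1 atm in a neutral solvent should be much faster than cleavage of the ring benzylic C–O bonds, so the reaction is stopped after two equivalents of H2.

Compound list
1 | syringaldehyde (4-hydroxy-3,5-dimethoxybenzaldehyde) | COc1cc(C=O)cc(OC)c1O | starting material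
2 | benzyl bromide | BrCc1ccccc1 | starting material
3 | 4-(benzyloxy)-3,5-dimethoxybenzaldehyde | COc1cc(C=O)cc(OC)c1OCc1ccccc1 | intermediate
4 | dimethyl (1-diazo-2-oxopropyl)phosphonate | COP(=O)(OC)C(=[N+]=[N-])C(C)=O | starting material
5 | 2-(benzyloxy)-5-ethynyl-1,3-dimethoxybenzene | COc1cc(C#C)cc(OC)c1OCc1ccccc1 | intermediate
6 | (tert-butyldiphenylsilyloxy)acetaldehyde | CC(C)(C)[Si](OCC=O)(c1ccccc1)c1ccccc1 | starting material
7 | lithium [4-(benzyloxy)-3,5-dimethoxyphenyl]acetylide (formed in the flask) | COc1cc(C#C[Li])cc(OC)c1OCc1ccccc1 | intermediate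
8 | rac-4-[4-(benzyloxy)-3,5-dimethoxyphenyl]-1-(tert-butyldiphenylsilyloxy)but-3-yn-2-ol (racemic, one stereocentre) | COc1cc(C#CC(O)CO[Si](c2ccccc2)(c2ccccc2)C(C)(C)C)cc(OC)c1OCc1ccccc1 | intermediate
9 | rac-4-[4-(benzyloxy)-3,5-dimethoxyphenyl]-1-(tert-butyldiphenylsilyloxy)but-3-yn-2-yl methanesulfonate (racemic) | COc1cc(C#CC(CO[Si](c2ccccc2)(c2ccccc2)C(C)(C)C)OS(C)(=O)=O)cc(OC)c1OCc1ccccc1 | intermediate
10 | {1-[4-(benzyloxy)-3,5-dimethoxyphenyl]-4-(tert-butyldiphenylsilyloxy)buta-1,2-dien-1-yl}indium iodide methanesulfonate (racemic allene, formed in the flask) | COc1cc(C(=C=CCO[Si](c2ccccc2)(c2ccccc2)C(C)(C)C)[In](I)OS(C)(=O)=O)cc(OC)c1OCc1ccccc1 | intermediate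
11 | rac-(1R,2S)-1,4-bis[4-(benzyloxy)-3,5-dimethoxyphenyl]-2-[(tert-butyldiphenylsilyloxy)methyl]but-3-yn-1-ol (anti) | COc1cc(C#C[C@@H](CO[Si](c2ccccc2)(c2ccccc2)C(C)(C)C)[C@@H](O)c2cc(OC)c(OCc3ccccc3)c(OC)c2)cc(OC)c1OCc1ccccc1 | intermediate
12 | methyl rac-(4S,5R)-2,5-bis[4-(benzyloxy)-3,5-dimethoxyphenyl]-4-[(tert-butyldiphenylsilyloxy)methyl]-4,5-dihydrofuran-3-carboxylate (4,5-trans) | COC(=O)C1=C(c2cc(OC)c(OCc3ccccc3)c(OC)c2)O[C@@H](c2cc(OC)c(OCc3ccccc3)c(OC)c2)[C@@H]1CO[Si](c1ccccc1)(c1ccccc1)C(C)(C)C | intermediate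
13 | methyl rac-(4S,5R)-2,5-bis[4-(benzyloxy)-3,5-dimethoxyphenyl]-4-(hydroxymethyl)-4,5-dihydrofuran-3-carboxylate | COC(=O)C1=C(c2cc(OC)c(OCc3ccccc3)c(OC)c2)O[C@@H](c2cc(OC)c(OCc3ccccc3)c(OC)c2)[C@@H]1CO | intermediate
14 | methyl rac-(2S,3R,4S,5R)-2,5-bis[4-(benzyloxy)-3,5-dimethoxyphenyl]-4-(hydroxymethyl)tetrahydrofuran-3-carboxylate (2,3-cis, 3,4-trans, 4,5-trans) | COc1cc([C@H]2O[C@@H](c3cc(OC)c(OCc4ccccc4)c(OC)c3)[C@H](CO)[C@H]2C(=O)OC)cc(OC)c1OCc1ccccc1 | intermediate
15 | methyl rac-(2S,3S,4S,5R)-2,5-bis[4-(benzyloxy)-3,5-dimethoxyphenyl]-4-(hydroxymethyl)tetrahydrofuran-3-carboxylate (2,3-trans, 3,4-cis, 4,5-trans; formed in the flask) | COc1cc([C@H]2O[C@@H](c3cc(OC)c(OCc4ccccc4)c(OC)c3)[C@H](CO)[C@@H]2C(=O)OC)cc(OC)c1OCc1ccccc1 | intermediate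
16 | rac-(3aS,4R,6S,6aS)-4,6-bis[4-(benzyloxy)-3,5-dimethoxyphenyl]tetrahydro-1H,3H-furo[3,4-c]furan-1-one (cis-fused, aryl groups exo) | COc1cc([C@H]2O[C@@H](c3cc(OC)c(OCc4ccccc4)c(OC)c3)[C@@H]3COC(=O)[C@H]23)cc(OC)c1OCc1ccccc1 | intermediate
17 | meso-(2S,3R,4S,5R)-{2,5-bis[4-(benzyloxy)-3,5-dimethoxyphenyl]tetrahydrofuran-3,4-diyl}dimethanol | COc1cc([C@H]2O[C@@H](c3cc(OC)c(OCc4ccccc4)c(OC)c3)[C@H](CO)[C@@H]2CO)cc(OC)c1OCc1ccccc1 | intermediate
18 | (2S,3R,4S,5R)-[2,5-bis(4-hydroxy-3,5-dimethoxyphenyl)tetrahydrofuran-3,4-diyl]dimethanol (meso) | COc1cc([C@H]2O[C@@H](c3cc(OC)c(O)c(OC)c3)[C@H](CO)[C@@H]2CO)cc(OC)c1O | target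

Total step count: 11. Longest linear sequence: 11 steps (1 → 3 → 5 → 8 → 9 → 11 → 12 → 13 → 14 → 16 → 17 → 18; aldehyde 3 re-enters in step 5).

Steps most likely to fail

Step 6. The catalytic cycle may stall on the hindered diaryl alkyne, the vinyl–palladium bond may be protonated before CO inserts, or the silyl ether may be lost so that the wrong oxygen closes the ring. The fallback sets out from 11 and comes back at 12. Iodocyclisation of 11 with I2 and NaHCO3 in MeCN at 0 °C closes the same O1–C2 bond in the 5-endo-dig mode and should give rac-(2R,3S)-2,5-bis[4-(benzyloxy)-3,5-dimethoxyphenyl]-3-[(tert-butyldiphenylsilyloxy)methyl]-4-iodo-2,3-dihydrofuran F1. Palladium-catalysed methoxycarbonylation of this vinyl iodide (Pd(OAc)2, dppf, CO 1 atm, MeOH, Et3N, DMF, 60 °C) then installs the ester carbon and gives 12.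

Step 8. The tetrasubstituted push–pull alkene may not turn over, or hydrogen may be delivered without control by the hydroxyl, which would put the C2 aryl on the wrong face.

Step 5. Anti selectivity may erode with the aromatic aldehyde, the aryl-substituted allenylindium may lose SE2′ regiocontrol, or the aryl-conjugated mesylate may decompose before oxidative addition. The fallback sets out from 6 (with 3) and comes back at 11; it forms the aryl–alkyne bond last.
- HC≡CMgBr adds to 6 (THF, 0 °C) to give rac-1-(tert-butyldiphenylsilyloxy)but-3-yn-2-ol F2.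
- MsCl/Et3N gives rac-1-(tert-butyldiphenylsilyloxy)but-3-yn-2-yl methanesulfonate F3.
- The same PdCl2(dppf)/InI propargylation with 3, now on a terminal-alkyne mesylate (the best-documented substrate class), should give rac-(1R,2S)-1-[4-(benzyloxy)-3,5-dimethoxyphenyl]-2-[(tert-butyldiphenylsilyloxy)methyl]but-3-yn-1-ol F4.
- Commercial 4-bromo-2,6-dimethoxyphenol is benzylated with 2 (K2CO3, DMF) to 2-(benzyloxy)-5-bromo-1,3-dimethoxybenzene F5.
- Copper-free Sonogashira coupling of F4 with F5 (PdCl2(MeCN)2, XPhos, Cs2CO3, MeCN, 70 °C) gives 11.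

Further compounds
F1 | step 6 | rac-(2R,3S)-2,5-bis[4-(benzyloxy)-3,5-dimethoxyphenyl]-3-[(tert-butyldiphenylsilyloxy)methyl]-4-iodo-2,3-dihydrofuran | IC1=C(c2cc(OC)c(OCc3ccccc3)c(OC)c2)O[C@@H](c2cc(OC)c(OCc3ccccc3)c(OC)c2)[C@@H]1CO[Si](c1ccccc1)(c1ccccc1)C(C)(C)C
F2 | step 5 | rac-1-(tert-butyldiphenylsilyloxy)but-3-yn-2-ol | C#CC(O)CO[Si](c1ccccc1)(c1ccccc1)C(C)(C)C
F3 | step 5 | rac-1-(tert-butyldiphenylsilyloxy)but-3-yn-2-yl methanesulfonate | C#CC(CO[Si](c1ccccc1)(c1ccccc1)C(C)(C)C)OS(C)(=O)=O
F4 | step 5 | rac-(1R,2S)-1-[4-(benzyloxy)-3,5-dimethoxyphenyl]-2-[(tert-butyldiphenylsilyloxy)methyl]but-3-yn-1-ol | C#C[C@@H](CO[Si](c1ccccc1)(c1ccccc1)C(C)(C)C)[C@@H](O)c1cc(OC)c(OCc2ccccc2)c(OC)c1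
F5 | step 5 | 2-(benzyloxy)-5-bromo-1,3-dimethoxybenzene | COc1cc(Br)cc(OC)c1OCc1ccccc1
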